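The flavanone is cut at the O1–C8a aryl ether bond of ring C. C8a sits on ring A between the prenylated C8 and C4a, so it maps onto the chelated phenol carbon of 2,4-dihydroxy-3-prenylbenzaldehyde, whose hydroxyl becomes a triflate. One palladium-catalysed intramolecular C–O coupling then joins the C2 carbinol oxygen to C8a and closes ring C without touching the C2–O bond, so the (S) centre set by CBS reduction passes through unchanged. The cyclisation substrate is an open-chain aryl triflate carrying a free (S) benzylic alcohol at C2 and a triisopropylsilyl ether at C4, preferred to a smaller silyl group because it cannot migrate to the C2 alkoxide.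

Key step: step 10

Remark: atom labels follow flavanone numbering (O1, C2, C3, C4, C4a to C8a; rings A, B, C) also in open-chain intermediates. C4 is carried as a mixture of epimers from step 7 to step 11, which is harmless because C4 becomes the carbonyl carbon in step 12.

Step 1
Reactants: 1 2,4-dihydroxybenzaldehyde; 2 3-chloro-3-methylbut-1-yne
Product: 3 2-hydroxy-4-[(2-methylbut-3-yn-2-yl)oxy]benzaldehyde
Conditions: DBU (1.3 equiv), CuCl2·2H2O (1 mol%), MeCN, 0 °C
Reagents that add atoms: none
Why: Copper-catalysed propargylic substitution of the tertiary chloride should etherify only the more acidic, unchelated 4-OH, because the 2-OH is held in a hydrogen bond to the aldehyde.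

Step 2
Reactants: 3 2-hydroxy-4-[(2-methylbut-3-yn-2-yl)oxy]benzaldehyde
Product: 4 2-hydroxy-4-[(2-methylbut-3-en-2-yl)oxy]benzaldehyde
Conditions: H2 (1 atm), Pd/CaCO3 poisoned with Pb(OAc)2, quinoline, EtOAc, rt
Reagents that add atoms: none
Why: Lindlar-type semihydrogenation should stop at the terminal alkene after one equivalent of H2, since the poisoned palladium surface reduces neither the alkene further nor the aldehyde at a useful rate.

Step 3
Reactants: 4 2-hydroxy-4-[(2-methylbut-3-en-2-yl)oxy]benzaldehyde
Product: 6 2,4-dihydroxy-3-(3-methylbut-2-en-1-yl)benzaldehyde, via ortho-dienone 5 (not isolated)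
Conditions: N,N-diethylaniline, 140 °C
Reagents that add atoms: none
Why: Aromatic Claisen rearrangement, in which the [3,3] shift transposes the 1,1-dimethylallyl unit so that it arrives as a prenyl group, preferentially at C3 because the chelated 2-hydroxy aldehyde localises double-bond character in the C3–C4 bond, after which dienone 5 tautomerises to the phenol.

Step 4
Reactants: 6 2,4-dihydroxy-3-(3-methylbut-2-en-1-yl)benzaldehyde
Product: 7 2-hydroxy-3-(3-methylbut-2-en-1-yl)-4-(triisopropylsilyloxy)benzaldehyde
Conditions: TIPSCl (1.05 equiv), imidazole, DMF, 0 °C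
Reagents that add atoms: chlorotriisopropylsilane, CC(C)[Si](Cl)(C(C)C)C(C)C
Why: Phenol silylation should go to O4 alone, because the 2-OH is hydrogen-bonded to the aldehyde and flanked by the formyl and prenyl groups.

Step 5
Reactants: 7 2-hydroxy-3-(3-methylbut-2-en-1-yl)-4-(triisopropylsilyloxy)benzaldehyde
Product: 8 6-formyl-2-(3-methylbut-2-en-1-yl)-3-(triisopropylsilyloxy)phenyl trifluoromethanesulfonate
Conditions: Tf2O (1.2 equiv), pyridine, CH2Cl2, –20 → 0 °C
Reagents that add atoms: trifluoromethanesulfonic anhydride, O=S(=O)(OS(=O)(=O)C(F)(F)F)C(F)(F)F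
Why: O-Sulfonylation with the highly reactive anhydride should overcome the chelation and hindrance of the remaining phenol, while the pyridine-buffered cold medium spares the silyl ether, the aldehyde and the alkene.

Step 6
Reactants: 9 2,2-dimethylchroman
Product: 10 1-(2,2-dimethylchroman-6-yl)ethanone
Conditions: Ac2O (1.5 equiv), Sc(OTf)3 (10 mol%), MeNO2, 50 °C
Reagents that add atoms: acetic anhydride, CC(=O)OC(C)=O
Why: Friedel–Crafts acylation of an alkyl aryl ether should go para to the ring oxygen (C6), the ortho position C8 being more hindered, and the catalytic metal triflate is mild enough not to cleave the tertiary alkyl aryl ether.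

Step 7
Reactants: 10 1-(2,2-dimethylchroman-6-yl)ethanone; 8 6-formyl-2-(3-methylbut-2-en-1-yl)-3-(triisopropylsilyloxy)phenyl trifluoromethanesulfonate
Product: 12 6-[3-(2,2-dimethylchroman-6-yl)-1-hydroxy-3-oxopropyl]-2-(3-methylbut-2-en-1-yl)-3-(triisopropylsilyloxy)phenyl trifluoromethanesulfonate (racemic), via lithium enolate 11 (not isolated)
Conditions: LiN(iPr)2 (1.05 equiv), THF, –78 °C; then 8, –78 °C; AcOH, –78 °C
Reagents that add atoms: none
Why: Directed aldol addition of the preformed lithium enolate to the non-enolisable aldehyde, quenched cold so that neither dehydration to the chalcone nor triflyl transfer to the aldolate can set in; the new C4 carbinol forms as a racemate, which is of no consequence.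

Step 8
Reactants: 12 6-[3-(2,2-dimethylchroman-6-yl)-1-hydroxy-3-oxopropyl]-2-(3-methylbut-2-en-1-yl)-3-(triisopropylsilyloxy)phenyl trifluoromethanesulfonate
Product: 13 6-[3-(2,2-dimethylchroman-6-yl)-3-oxo-1-(triisopropylsilyloxy)propyl]-2-(3-methylbut-2-en-1-yl)-3-(triisopropylsilyloxy)phenyl trifluoromethanesulfonate (racemic)
Conditions: TIPSOTf (1.3 equiv), 2,6-lutidine, CH2Cl2, –78 → 0 °C
Reagents that add atoms: triisopropylsilyl trifluoromethanesulfonate, CC(C)[Si](OS(=O)(=O)C(F)(F)F)(C(C)C)C(C)C
Why: Silyl ether formation with a silyl triflate and a hindered base caps the β-hydroxy ketone before it can undergo retro-aldol cleavage or elimination, and the bulky triisopropylsilyl group is chosen because it resists 1,3-migration to a neighbouring alkoxide.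

Step 9
Reactants: 13 6-[3-(2,2-dimethylchroman-6-yl)-3-oxo-1-(triisopropylsilyloxy)propyl]-2-(3-methylbut-2-en-1-yl)-3-(triisopropylsilyloxy)phenyl trifluoromethanesulfonate
Product: 14 6-[(3S)-3-(2,2-dimethylchroman-6-yl)-3-hydroxy-1-(triisopropylsilyloxy)propyl]-2-(3-methylbut-2-en-1-yl)-3-(triisopropylsilyloxy)phenyl trifluoromethanesulfonate (both epimers at the silyloxy carbon)
Conditions: (R)-2-methyl-CBS-oxazaborolidine (20 mol%), catecholborane (1.8 equiv), toluene, –78 → –40 °C; MeOH, pH 7 buffer
Reagents that add atoms: none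
Why: Corey–Bakshi–Shibata reduction, in which the (R)-oxazaborolidine binds the ketone with the aryl group as the large substituent and delivers hydride to the Re face, should set C2 as (S) under catalyst control for both C4 epimers, and catecholborane is used because it does not hydroborate the prenyl alkene at this temperature.

Step 10
Reactants: 14 6-[(3S)-3-(2,2-dimethylchroman-6-yl)-3-hydroxy-1-(triisopropylsilyloxy)propyl]-2-(3-methylbut-2-en-1-yl)-3-(triisopropylsilyloxy)phenyl trifluoromethanesulfonate
Product: 15 (2S)-2-(2,2-dimethylchroman-6-yl)-8-(3-methylbut-2-en-1-yl)-4,7-bis(triisopropylsilyloxy)chroman (both epimers at C4)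
Conditions: Pd(OAc)2 (5 mol%), 2-di-tert-butylphosphino-2',4',6'-triisopropylbiphenyl (7.5 mol%), Cs2CO3 (1.5 equiv), toluene, 80 °C
Reagents that add atoms: none
Why: Zerovalent palladium, generated in the flask from Pd(OAc)2 and the phosphine, adds oxidatively to the C8a–OTf bond, Cs2CO3 exchanges triflate on palladium for the C2 alkoxide, and C(sp2)–O reductive elimination releases the chroman; this is a Buchwald-type intramolecular aryl etherification, known for aryl halides and sulfonates tethered to secondary alcohols. Ring C closes as a six-membered ring by extrusion of palladium from a seven-membered aryl(alkoxo)palladium chelate (Pd, C8a, C4a, C4, C3, C2, O1), so no attack trajectory at a carbon centre is involved. No stereocentre is created: the C2–O bond is never broken, so the (S) configuration is retained, and C4 remains an epimer mixture. The step needs C–O reductive elimination to outrun β-hydride elimination from the benzylic palladium alkoxide, which the bulky, electron-rich di-tert-butylphosphine and the two ortho substituents on the aryl ligand (C8 prenyl, C4a chain) should promote. Site selectivity for O1 is secured by capping O4 as a triisopropylsilyl ether that does not shuttle to the C2 alkoxide, and with C4 at the alcohol level there is no β-hydroxy ketone that base could cleave by retro-aldol reaction or dehydrate.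

Step 11
Reactants: 15 (2S)-2-(2,2-dimethylchroman-6-yl)-8-(3-methylbut-2-en-1-yl)-4,7-bis(triisopropylsilyloxy)chroman
Product: 16 (2S)-2-(2,2-dimethylchroman-6-yl)-8-(3-methylbut-2-en-1-yl)chroman-4,7-diol (both epimers at C4)
Conditions: Bu4NF (3 equiv), THF, 0 °C → rt; AcOH quench
Reagents that add atoms: none
Why: Fluoride-driven desilylation should remove the aryl and the alkyl silyl ether in one operation, and because ring C carries no carbonyl yet, the basic medium can neither open the ring nor epimerise C2.

Step 12
Reactants: 16 (2S)-2-(2,2-dimethylchroman-6-yl)-8-(3-methylbut-2-en-1-yl)chroman-4,7-diol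
Product: 17 euchrenone a17, (2S)-2-(2,2-dimethylchroman-6-yl)-7-hydroxy-8-(3-methylbut-2-en-1-yl)chroman-4-one
Conditions: activated MnO2 (15 equiv), CH2Cl2, rt
Reagents that add atoms: none
Why: MnO2 oxidation is selective for the benzylic C4 carbinol and converges both C4 epimers on the ketone, and it runs on a neutral solid surface, so the flavanone never meets base that could racemise C2 by ring opening to the chalcone.

Compound list
1 | 2,4-dihydroxybenzaldehyde | O=Cc1ccc(O)cc1O | starting material
2 | 3-chloro-3-methylbut-1-yne | CC(C)(Cl)C#C | starting material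
3 | 2-hydroxy-4-[(2-methylbut-3-yn-2-yl)oxy]benzaldehyde | O=Cc1ccc(OC(C)(C)C#C)cc1O | intermediate
4 | 2-hydroxy-4-[(2-methylbut-3-en-2-yl)oxy]benzaldehyde | O=Cc1ccc(OC(C)(C)C=C)cc1O | intermediate
5 | 2-hydroxy-3-(3-methylbut-2-en-1-yl)-4-oxocyclohexa-1,5-diene-1-carbaldehyde (racemic Claisen dienone) | O=CC1=C(O)C(CC=C(C)C)C(=O)C=C1 | intermediate (not isolated)
6 | 2,4-dihydroxy-3-(3-methylbut-2-en-1-yl)benzaldehyde | CC(C)=CCc1c(O)ccc(C=O)c1O | intermediate
7 | 2-hydroxy-3-(3-methylbut-2-en-1-yl)-4-(triisopropylsilyloxy)benzaldehyde | CC(C)=CCc1c(O[Si](C(C)C)(C(C)C)C(C)C)ccc(C=O)c1O | intermediate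
8 | 6-formyl-2-(3-methylbut-2-en-1-yl)-3-(triisopropylsilyloxy)phenyl trifluoromethanesulfonate | CC(C)=CCc1c(O[Si](C(C)C)(C(C)C)C(C)C)ccc(C=O)c1OS(=O)(=O)C(F)(F)F | intermediate
9 | 2,2-dimethylchroman | CC1(C)CCc2ccccc2O1 | starting material
10 | 1-(2,2-dimethylchroman-6-yl)ethanone | CC(=O)c1ccc2c(c1)CCC(C)(C)O2 | intermediate
11 | lithium 1-(2,2-dimethylchroman-6-yl)ethen-1-olate | [Li]OC(=C)c1ccc2c(c1)CCC(C)(C)O2 | intermediate (not isolated)
12 | 6-[3-(2,2-dimethylchroman-6-yl)-1-hydroxy-3-oxopropyl]-2-(3-methylbut-2-en-1-yl)-3-(triisopropylsilyloxy)phenyl trifluoromethanesulfonate (racemic) | CC(C)=CCc1c(O[Si](C(C)C)(C(C)C)C(C)C)ccc(C(O)CC(=O)c2ccc3c(c2)CCC(C)(C)O3)c1OS(=O)(=O)C(F)(F)F | intermediate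
13 | 6-[3-(2,2-dimethylchroman-6-yl)-3-oxo-1-(triisopropylsilyloxy)propyl]-2-(3-methylbut-2-en-1-yl)-3-(triisopropylsilyloxy)phenyl trifluoromethanesulfonate (racemic) | CC(C)=CCc1c(O[Si](C(C)C)(C(C)C)C(C)C)ccc(C(O[Si](C(C)C)(C(C)C)C(C)C)CC(=O)c2ccc3c(c2)CCC(C)(C)O3)c1OS(=O)(=O)C(F)(F)F | intermediate
14 | 6-[(3S)-3-(2,2-dimethylchroman-6-yl)-3-hydroxy-1-(triisopropylsilyloxy)propyl]-2-(3-methylbut-2-en-1-yl)-3-(triisopropylsilyloxy)phenyl trifluoromethanesulfonate (both epimers at the silyloxy carbon) | CC(C)=CCc1c(O[Si](C(C)C)(C(C)C)C(C)C)ccc(C(O[Si](C(C)C)(C(C)C)C(C)C)C[C@H](O)c2ccc3c(c2)CCC(C)(C)O3)c1OS(=O)(=O)C(F)(F)F | intermediate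
15 | (2S)-2-(2,2-dimethylchroman-6-yl)-8-(3-methylbut-2-en-1-yl)-4,7-bis(triisopropylsilyloxy)chroman (both epimers at C4) | CC(C)=CCc1c(O[Si](C(C)C)(C(C)C)C(C)C)ccc2c1O[C@H](c1ccc3c(c1)CCC(C)(C)O3)CC2O[Si](C(C)C)(C(C)C)C(C)C | intermediate
16 | (2S)-2-(2,2-dimethylchroman-6-yl)-8-(3-methylbut-2-en-1-yl)chroman-4,7-diol (both epimers at C4) | CC(C)=CCc1c(O)ccc2c1O[C@H](c1ccc3c(c1)CCC(C)(C)O3)CC2O | intermediate
17 | euchrenone a17, (2S)-2-(2,2-dimethylchroman-6-yl)-7-hydroxy-8-(3-methylbut-2-en-1-yl)chroman-4-one | CC(C)=CCc1c(O)ccc2c1O[C@H](c1ccc3c(c1)CCC(C)(C)O3)CC2=O | target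

Total step count: 12. Longest linear sequence: 11 steps (steps 1–5 and 7–12, from 2,4-dihydroxybenzaldehyde); step 6 is a one-step side branch.

Steps most likely to fail

Step 10. The benzylic palladium alkoxide may undergo β-hydride elimination, which oxidises C2 to the ketone and reduces the triflate to C–H. Oxidative addition at the doubly ortho-substituted triflate may also be slow, or base may cleave the S–O bond of the triflate. The fallback closes ring C at the other ether bond, O1–C2, by a Mitsunobu reaction with inversion. It sets out from ketone 13. Corey–Bakshi–Shibata reduction with the (S)-oxazaborolidine and catecholborane would give the C2-epimeric alcohol 6-[(3R)-3-(2,2-dimethylchroman-6-yl)-3-hydroxy-1-(triisopropylsilyloxy)propyl]-2-(3-methylbut-2-en-1-yl)-3-(triisopropylsilyloxy)phenyl trifluoromethanesulfonate F1. Brief treatment with Et4NOH in dioxane at room temperature would cleave the S–O bond of the triflate, which here serves as a phenol protecting group, and give 6-[(3R)-3-(2,2-dimethylchroman-6-yl)-3-hydroxy-1-(triisopropylsilyloxy)propyl]-2-(3-methylbut-2-en-1-yl)-3-(triisopropylsilyloxy)phenol F2. PPh3 and diisopropyl azodicarboxylate in THF at 0 °C would then let the C8a phenol displace the activated (R) carbinol with inversion and deliver 15, where the route is rejoined. Partial ionisation of the electron-rich benzylic oxyphosphonium ion, with erosion of enantiopurity, is the reason this closure is held in reserve.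

Step 12. The free, electron-rich phenol may be oxidised or coupled on the MnO2 surface, or the oxidation may stall. The fallback protects, oxidises and deprotects, and sets out from diol 16. TBSCl (1.05 equiv) and imidazole in CH2Cl2 at 0 °C should silylate the phenol in preference to the hindered secondary alcohol and give (2S)-7-(tert-butyldimethylsilyloxy)-2-(2,2-dimethylchroman-6-yl)-8-(3-methylbut-2-en-1-yl)chroman-4-ol F3. Dess–Martin periodinane with NaHCO3 in CH2Cl2 would oxidise C4 to give (2S)-7-(tert-butyldimethylsilyloxy)-2-(2,2-dimethylchroman-6-yl)-8-(3-methylbut-2-en-1-yl)chroman-4-one F4. Bu4NF buffered with AcOH in THF at 0 °C would free the phenol without base-induced ring opening and give 17.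

Step 9. Facial selectivity may be poor for the C4 epimer that is mismatched with the catalyst, and the prenyl alkene may be hydroborated in competition. The fallback leaves boron hydrides altogether and sets out from ketone 13. Noyori–Ikariya asymmetric transfer hydrogenation with RuCl(p-cymene)[(S,S)-TsDPEN] and HCO2H/Et3N (5:2) in CH2Cl2 at room temperature distinguishes the enantiofaces through a CH–π contact with the aryl ring, not through steric size. It should give the (S) alcohol 14 directly, so no new compound arises (F0).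

Further compounds
F1 | step 10 | 6-[(3R)-3-(2,2-dimethylchroman-6-yl)-3-hydroxy-1-(triisopropylsilyloxy)propyl]-2-(3-methylbut-2-en-1-yl)-3-(triisopropylsilyloxy)phenyl trifluoromethanesulfonate | CC(C)=CCc1c(O[Si](C(C)C)(C(C)C)C(C)C)ccc(C(O[Si](C(C)C)(C(C)C)C(C)C)C[C@@H](O)c2ccc3c(c2)CCC(C)(C)O3)c1OS(=O)(=O)C(F)(F)F
F2 | step 10 | 6-[(3R)-3-(2,2-dimethylchroman-6-yl)-3-hydroxy-1-(triisopropylsilyloxy)propyl]-2-(3-methylbut-2-en-1-yl)-3-(triisopropylsilyloxy)phenol | CC(C)=CCc1c(O[Si](C(C)C)(C(C)C)C(C)C)ccc(C(O[Si](C(C)C)(C(C)C)C(C)C)C[C@@H](O)c2ccc3c(c2)CCC(C)(C)O3)c1O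
F3 | step 12 | (2S)-7-(tert-butyldimethylsilyloxy)-2-(2,2-dimethylchroman-6-yl)-8-(3-methylbut-2-en-1-yl)chroman-4-ol | CC(C)=CCc1c(O[Si](C)(C)C(C)(C)C)ccc2c1O[C@H](c1ccc3c(c1)CCC(C)(C)O3)CC2O
F4 | step 12 | (2S)-7-(tert-butyldimethylsilyloxy)-2-(2,2-dimethylchroman-6-yl)-8-(3-methylbut-2-en-1-yl)chroman-4-one | CC(C)=CCc1c(O[Si](C)(C)C(C)(C)C)ccc2c1O[C@H](c1ccc3c(c1)CCC(C)(C)O3)CC2=O
F0 | step 9 | none | none
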